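**Plan**

Locants follow the 3,7-dioxabicyclo[3.3.0]octane core: C1 acetoxy-bearing ring-fusion carbon, C2 guaiacyl-bearing carbon, O3, C4, C5 ring-fusion CH, C6 veratryl-bearing carbon, O7, C8.
Retrosynthesis: cut O–acetyl and O–benzyl; return C4 to a lactone carbonyl; take O3 out of the C2–O3 bond, which leaves a cyclobutanone (C2, C4, C5, C1); cut C2–C4 and C1–C5 to a ketene and a (Z)-silyl enol ether joined through C6–O7–C8; cut O7–C8.
Forward: the ether tether is made by O–H insertion; one intramolecular ketene [2+2] closes the veratryl oxolane (C1, C5, C6, O7, C8) and the cyclobutanone together; oxygen insertion then enlarges the four-membered carbocycle to the five-membered guaiacyl-bearing ring; C4 is deoxygenated, the C1 oxygen acetylated, the phenol freed.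
Enabling feature: the array O3–C2H(aryl)–C1(O)(C8), with C4 on the other side of O3. Without O3 it is a 2-aryl-3-siloxycyclobutanone, the adduct of a ketene and a silyl enol ether, and its electron-rich benzylic carbon C2 is the one that migrates to oxygen.
Stereochemistry: C6 from asymmetric transfer hydrogenation; C1, C2 and C5 from the cycloaddition (cis ring fusion, suprafacial addition to the (Z)-enol ether, C6 aryl on the convex face); the ring enlargement keeps the configuration at C2.

Key step: step 7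

Assumption: compounds 1 and 3 are taken as commercially available.

**Route**

Step 1
Reactants: 1 ethyl 3-(3,4-dimethoxyphenyl)-3-oxopropanoate
Product: 2 ethyl (3S)-3-(3,4-dimethoxyphenyl)-3-hydroxypropanoate
Conditions: RuCl[(S,S)-TsDPEN](p-cymene) (1 mol%), HCO2H/Et3N (5:2), 30 °C
Reagents that add atoms: none
Why: Noyori–Ikariya asymmetric transfer hydrogenation of an aryl ketone, in which the (S,S)-TsDPEN ruthenium hydride is expected, by analogy with acetophenone (aryl large, CH2CO2Et small), to deliver hydride to the face that gives the (S)-benzylic carbinol, the future C6.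

Step 2
Reactants: 3 [4-(benzyloxy)-3-methoxyphenyl]acetic acid
Product: 5 1-[4-(benzyloxy)-3-methoxyphenyl]-3-diazopropan-2-one, via acid chloride 4 (not isolated)
Conditions: (COCl)2, DMF (cat.), CH2Cl2, 0 °C → rt; then CH2N2 (3 equiv), Et2O, 0 °C
Reagents that add atoms: oxalyl chloride, ClC(=O)C(=O)Cl (chlorine of 4 only); diazomethane, C=[N+]=[N-]
Why: Acylation of diazomethane by an acid chloride (first stage of the Arndt–Eistert sequence), with excess diazomethane taking up the hydrogen chloride so that the diazo ketone is not converted into a chloromethyl ketone.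

Step 3
Reactants: 2 ethyl (3S)-3-(3,4-dimethoxyphenyl)-3-hydroxypropanoate; 5 1-[4-(benzyloxy)-3-methoxyphenyl]-3-diazopropan-2-one
Product: 6 ethyl (3S)-3-{3-[4-(benzyloxy)-3-methoxyphenyl]-2-oxopropoxy}-3-(3,4-dimethoxyphenyl)propanoate
Conditions: Rh2(OAc)4 (1 mol%), CH2Cl2, rt, 5 (1.5 equiv) added slowly by syringe pump to 2
Reagents that add atoms: none
Why: Rhodium-carbenoid O–H insertion of an α-diazo ketone into a secondary alcohol, a neutral etherification that avoids base-induced retro-oxa-Michael loss of the β-alkoxy ester and does not touch the carbinol stereocenter.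

Step 4
Reactants: 6 ethyl (3S)-3-{3-[4-(benzyloxy)-3-methoxyphenyl]-2-oxopropoxy}-3-(3,4-dimethoxyphenyl)propanoate
Product: 7 (3S)-3-{3-[4-(benzyloxy)-3-methoxyphenyl]-2-oxopropoxy}-3-(3,4-dimethoxyphenyl)propanoic acid
Conditions: LiOH·H2O, THF/H2O (3:1), 0 °C; then 1 M HCl to pH 3
Reagents that add atoms: lithium hydroxide, [Li+].[OH-]
Why: Ester saponification, in which hydroxide adds to the ester carbonyl at 0 °C much faster than the ketone is enolised or the β-alkoxide is eliminated, so that C6 and the ether survive.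

Step 5
Reactants: 7 (3S)-3-{3-[4-(benzyloxy)-3-methoxyphenyl]-2-oxopropoxy}-3-(3,4-dimethoxyphenyl)propanoic acid
Product: 9 (3S)-3-{[(2Z)-3-[4-(benzyloxy)-3-methoxyphenyl]-2-[(tert-butyldimethylsilyl)oxy]prop-2-en-1-yl]oxy}-3-(3,4-dimethoxyphenyl)propanoic acid, via bis-silyl derivative 8 (not isolated)
Conditions: TBSOTf (2.5 equiv), Et3N (4 equiv), CH2Cl2, −78 → 0 °C; then K2CO3 (0.2 equiv), THF/H2O, 0 °C, 15 min; pH 5 phosphate buffer
Reagents that add atoms: tert-butyldimethylsilyl trifluoromethanesulfonate, CC(C)(C)[Si](C)(C)OS(=O)(=O)C(F)(F)F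
Why: Soft enolisation with a silyl triflate and a tertiary amine, which should give the thermodynamic silyl enol ether conjugated with the arene in the (Z) geometry (aryl cis to the siloxy group, avoiding allylic strain with the CH2O substituent), while the silyl ester formed at the same time is hydrolysed selectively by the mild aqueous carbonate.

Step 6
Reactants: 9 (3S)-3-{[(2Z)-3-[4-(benzyloxy)-3-methoxyphenyl]-2-[(tert-butyldimethylsilyl)oxy]prop-2-en-1-yl]oxy}-3-(3,4-dimethoxyphenyl)propanoic acid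
Product: 12 (1S,4S,5R,7R)-7-[4-(benzyloxy)-3-methoxyphenyl]-1-[(tert-butyldimethylsilyl)oxy]-4-(3,4-dimethoxyphenyl)-3-oxabicyclo[3.2.0]heptan-6-one, via acid chloride 10 (not isolated), via ketene 11 (not isolated)
Conditions: 1-chloro-N,N,2-trimethylprop-1-en-1-amine (1.1 equiv), CH2Cl2, 0 °C; then added slowly to Et3N (3 equiv), toluene, 80 °C (0.01 M)
Reagents that add atoms: 1-chloro-N,N,2-trimethylprop-1-en-1-amine, CC(C)=C(Cl)N(C)C (chlorine of 10 only; no atoms remain in 12)
Why: Intramolecular ketene–enol ether [2+2] cycloaddition: the nucleophilic benzylic carbon C2 of the enol ether attacks the ketene carbonyl carbon C4 and the siloxy-stabilised carbon C1 closes onto the ketene α-carbon C5, the three-atom tether (C6, O7, C8) enforcing the cis-fused 3-oxabicyclo[3.2.0]heptan-6-one; suprafacial addition to the (Z)-enol ether sets aryl cis to siloxy at C2/C1, and the C6 aryl group is expected to take the convex face of the forming five-membered ring, which sets C5 and C1 relative to C6.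

Step 7
Reactants: 12 (1S,4S,5R,7R)-7-[4-(benzyloxy)-3-methoxyphenyl]-1-[(tert-butyldimethylsilyl)oxy]-4-(3,4-dimethoxyphenyl)-3-oxabicyclo[3.2.0]heptan-6-one
Product: 13 (1S,2R,5R,6S)-2-[4-(benzyloxy)-3-methoxyphenyl]-1-[(tert-butyldimethylsilyl)oxy]-6-(3,4-dimethoxyphenyl)-3,7-dioxabicyclo[3.3.0]octan-4-one
Conditions: m-CPBA (1.3 equiv), NaHCO3, CH2Cl2, 0 °C
Reagents that add atoms: 3-chloroperbenzoic acid, OOC(=O)c1cccc(Cl)c1
Why: Baeyer–Villiger oxidation: the peracid adds to the strained four-ring carbonyl C4 to give the Criegee adduct, from which the C2–C4 bond antiperiplanar to the breaking O–O bond shifts to oxygen with loss of 3-chlorobenzoate, so that O3 is inserted between C4 and C2. The closest known reaction type is the peracid ring expansion of bicyclo[3.2.0]heptan-6-ones and 3-alkoxycyclobutanones to γ-lactones. No ring is closed by cyclization: the cyclobutanone (C2, C4, C5, C1) is enlarged by one atom through a 1,2-shift of carbon to oxygen, driven by release of four-ring strain, into the five-membered lactone (C2, O3, C4, C5, C1), which is the guaiacyl-bearing ring of the target at the lactone oxidation level. No stereocenter is created: the migrating carbon C2 keeps its configuration, so C1, C2, C5 and C6 pass unchanged from the cycloadduct into 13. The step needs migration of C2 and not of the ring-fusion carbon C5, which the electron-rich 4-benzyloxy-3-methoxyphenyl group on C2 should secure by stabilising the electron-deficient migrating center, while C5 is deactivated by oxygen-bearing neighbours on both sides (C6 and C1). It also needs chemoselectivity for the ketone over the two alkoxyarenes, which the high reactivity of a cyclobutanone toward buffered peracid at 0 °C should provide.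

Step 8
Reactants: 13 (1S,2R,5R,6S)-2-[4-(benzyloxy)-3-methoxyphenyl]-1-[(tert-butyldimethylsilyl)oxy]-6-(3,4-dimethoxyphenyl)-3,7-dioxabicyclo[3.3.0]octan-4-one
Product: 14 (1S,2R,5R,6S)-2-[4-(benzyloxy)-3-methoxyphenyl]-1-[(tert-butyldimethylsilyl)oxy]-6-(3,4-dimethoxyphenyl)-3,7-dioxabicyclo[3.3.0]octan-4-ol (both C4 epimers)
Conditions: i-Bu2AlH (1.2 equiv), CH2Cl2, −78 °C; aq. potassium sodium tartrate work-up
Reagents that add atoms: none
Why: Partial reduction of a γ-lactone with i-Bu2AlH at −78 °C, where the aluminium hemiacetal is stable until work-up and the five-membered ring made in step 7 stays closed as the lactol, whose new hemiacetal center is removed in step 9.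

Step 9
Reactants: 14 (1S,2R,5R,6S)-2-[4-(benzyloxy)-3-methoxyphenyl]-1-[(tert-butyldimethylsilyl)oxy]-6-(3,4-dimethoxyphenyl)-3,7-dioxabicyclo[3.3.0]octan-4-ol
Product: 15 (1S,2R,5R,6S)-2-[4-(benzyloxy)-3-methoxyphenyl]-1-[(tert-butyldimethylsilyl)oxy]-6-(3,4-dimethoxyphenyl)-3,7-dioxabicyclo[3.3.0]octane
Conditions: Et3SiH (3 equiv), BF3·OEt2 (1.5 equiv), CH2Cl2, −78 → −40 °C
Reagents that add atoms: none
Why: Ionic hydrogenation of a lactol (Lewis-acid ionisation to the cyclic oxocarbenium ion, then hydride transfer from the silane), which turns C4 into a methylene group without opening the ring and creates no stereocenter, the low temperature being chosen so that the benzylic C–O bonds at C2 and C6 do not ionise.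

Step 10
Reactants: 15 (1S,2R,5R,6S)-2-[4-(benzyloxy)-3-methoxyphenyl]-1-[(tert-butyldimethylsilyl)oxy]-6-(3,4-dimethoxyphenyl)-3,7-dioxabicyclo[3.3.0]octane
Product: 16 (1S,2R,5R,6S)-2-[4-(benzyloxy)-3-methoxyphenyl]-6-(3,4-dimethoxyphenyl)-3,7-dioxabicyclo[3.3.0]octan-1-ol
Conditions: Bu4NF (1 M in THF), THF, rt → 45 °C
Reagents that add atoms: none
Why: Fluoride-induced cleavage of the silyl ether, driven by the strong Si–F bond, which frees the tertiary C1 hydroxyl while the aryl benzyl ether and both oxolane rings are inert.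

Step 11
Reactants: 16 (1S,2R,5R,6S)-2-[4-(benzyloxy)-3-methoxyphenyl]-6-(3,4-dimethoxyphenyl)-3,7-dioxabicyclo[3.3.0]octan-1-ol
Product: 17 (1S,2R,5R,6S)-2-[4-(benzyloxy)-3-methoxyphenyl]-6-(3,4-dimethoxyphenyl)-3,7-dioxabicyclo[3.3.0]octan-1-yl acetate
Conditions: Ac2O (5 equiv), Et3N, DMAP (0.5 equiv), CH2Cl2, rt → 40 °C
Reagents that add atoms: acetic anhydride, CC(=O)OC(C)=O
Why: DMAP-catalysed acyl transfer (Steglich-type acetylation), in which the N-acetylpyridinium ion is electrophilic enough to acylate the hindered tertiary ring-fusion alcohol without any acid that could ionise the benzylic ethers.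

Step 12
Reactants: 17 (1S,2R,5R,6S)-2-[4-(benzyloxy)-3-methoxyphenyl]-6-(3,4-dimethoxyphenyl)-3,7-dioxabicyclo[3.3.0]octan-1-yl acetate
Product: 18 (1S,2R,5R,6S)-6-(3,4-dimethoxyphenyl)-2-(4-hydroxy-3-methoxyphenyl)-3,7-dioxabicyclo[3.3.0]octan-1-yl acetate
Conditions: H2 (1 atm), 10% Pd/C, EtOAc, rt
Reagents that add atoms: none
Why: Hydrogenolysis of an aryl benzyl ether over palladium, which under neutral conditions in ethyl acetate is expected to be much faster than hydrogenolysis of the two cyclic benzylic C–O bonds or any change at the tertiary acetate.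

**Compound list**

1 | ethyl 3-(3,4-dimethoxyphenyl)-3-oxopropanoate | CCOC(=O)CC(=O)c1ccc(OC)c(OC)c1 | starting material
2 | ethyl (3S)-3-(3,4-dimethoxyphenyl)-3-hydroxypropanoate | CCOC(=O)C[C@H](O)c1ccc(OC)c(OC)c1 | intermediate
3 | [4-(benzyloxy)-3-methoxyphenyl]acetic acid | COc1cc(CC(=O)O)ccc1OCc1ccccc1 | starting material
4 | [4-(benzyloxy)-3-methoxyphenyl]acetyl chloride | COc1cc(CC(=O)Cl)ccc1OCc1ccccc1 | intermediate
5 | 1-[4-(benzyloxy)-3-methoxyphenyl]-3-diazopropan-2-one | COc1cc(CC(=O)C=[N+]=[N-])ccc1OCc1ccccc1 | intermediate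
6 | ethyl (3S)-3-{3-[4-(benzyloxy)-3-methoxyphenyl]-2-oxopropoxy}-3-(3,4-dimethoxyphenyl)propanoate | CCOC(=O)C[C@H](OCC(=O)Cc1ccc(OCc2ccccc2)c(OC)c1)c1ccc(OC)c(OC)c1 | intermediate
7 | (3S)-3-{3-[4-(benzyloxy)-3-methoxyphenyl]-2-oxopropoxy}-3-(3,4-dimethoxyphenyl)propanoic acid | OC(=O)C[C@H](OCC(=O)Cc1ccc(OCc2ccccc2)c(OC)c1)c1ccc(OC)c(OC)c1 | intermediate
8 | tert-butyldimethylsilyl (3S)-3-{[(2Z)-3-[4-(benzyloxy)-3-methoxyphenyl]-2-[(tert-butyldimethylsilyl)oxy]prop-2-en-1-yl]oxy}-3-(3,4-dimethoxyphenyl)propanoate | CC(C)(C)[Si](C)(C)OC(=O)C[C@H](OC/C(O[Si](C)(C)C(C)(C)C)=C/c1ccc(OCc2ccccc2)c(OC)c1)c1ccc(OC)c(OC)c1 | intermediate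
9 | (3S)-3-{[(2Z)-3-[4-(benzyloxy)-3-methoxyphenyl]-2-[(tert-butyldimethylsilyl)oxy]prop-2-en-1-yl]oxy}-3-(3,4-dimethoxyphenyl)propanoic acid | OC(=O)C[C@H](OC/C(O[Si](C)(C)C(C)(C)C)=C/c1ccc(OCc2ccccc2)c(OC)c1)c1ccc(OC)c(OC)c1 | intermediate
10 | (3S)-3-{[(2Z)-3-[4-(benzyloxy)-3-methoxyphenyl]-2-[(tert-butyldimethylsilyl)oxy]prop-2-en-1-yl]oxy}-3-(3,4-dimethoxyphenyl)propanoyl chloride | ClC(=O)C[C@H](OC/C(O[Si](C)(C)C(C)(C)C)=C/c1ccc(OCc2ccccc2)c(OC)c1)c1ccc(OC)c(OC)c1 | intermediate
11 | (3S)-3-{[(2Z)-3-[4-(benzyloxy)-3-methoxyphenyl]-2-[(tert-butyldimethylsilyl)oxy]prop-2-en-1-yl]oxy}-3-(3,4-dimethoxyphenyl)prop-1-en-1-one (ketene) | O=C=C[C@H](OC/C(O[Si](C)(C)C(C)(C)C)=C/c1ccc(OCc2ccccc2)c(OC)c1)c1ccc(OC)c(OC)c1 | intermediate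
12 | (1S,4S,5R,7R)-7-[4-(benzyloxy)-3-methoxyphenyl]-1-[(tert-butyldimethylsilyl)oxy]-4-(3,4-dimethoxyphenyl)-3-oxabicyclo[3.2.0]heptan-6-one (cis-fused; aryl on C7 cis to the siloxy group; aryl on C4 on the convex face) | COc1cc([C@H]2C(=O)[C@@H]3[C@@H](c4ccc(OC)c(OC)c4)OC[C@]23O[Si](C)(C)C(C)(C)C)ccc1OCc1ccccc1 | intermediate
13 | (1S,2R,5R,6S)-2-[4-(benzyloxy)-3-methoxyphenyl]-1-[(tert-butyldimethylsilyl)oxy]-6-(3,4-dimethoxyphenyl)-3,7-dioxabicyclo[3.3.0]octan-4-one | COc1cc([C@H]2OC(=O)[C@@H]3[C@@H](c4ccc(OC)c(OC)c4)OC[C@]23O[Si](C)(C)C(C)(C)C)ccc1OCc1ccccc1 | intermediate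
14 | (1S,2R,5R,6S)-2-[4-(benzyloxy)-3-methoxyphenyl]-1-[(tert-butyldimethylsilyl)oxy]-6-(3,4-dimethoxyphenyl)-3,7-dioxabicyclo[3.3.0]octan-4-ol (both C4 epimers) | COc1cc([C@H]2OC(O)[C@@H]3[C@@H](c4ccc(OC)c(OC)c4)OC[C@]23O[Si](C)(C)C(C)(C)C)ccc1OCc1ccccc1 | intermediate
15 | (1S,2R,5R,6S)-2-[4-(benzyloxy)-3-methoxyphenyl]-1-[(tert-butyldimethylsilyl)oxy]-6-(3,4-dimethoxyphenyl)-3,7-dioxabicyclo[3.3.0]octane | COc1cc([C@H]2OC[C@@H]3[C@@H](c4ccc(OC)c(OC)c4)OC[C@]23O[Si](C)(C)C(C)(C)C)ccc1OCc1ccccc1 | intermediate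
16 | (1S,2R,5R,6S)-2-[4-(benzyloxy)-3-methoxyphenyl]-6-(3,4-dimethoxyphenyl)-3,7-dioxabicyclo[3.3.0]octan-1-ol | COc1cc([C@H]2OC[C@@H]3[C@@H](c4ccc(OC)c(OC)c4)OC[C@]23O)ccc1OCc1ccccc1 | intermediate
17 | (1S,2R,5R,6S)-2-[4-(benzyloxy)-3-methoxyphenyl]-6-(3,4-dimethoxyphenyl)-3,7-dioxabicyclo[3.3.0]octan-1-yl acetate | COc1cc([C@H]2OC[C@@H]3[C@@H](c4ccc(OC)c(OC)c4)OC[C@]23OC(C)=O)ccc1OCc1ccccc1 | intermediate
18 | (1S,2R,5R,6S)-6-(3,4-dimethoxyphenyl)-2-(4-hydroxy-3-methoxyphenyl)-3,7-dioxabicyclo[3.3.0]octan-1-yl acetate | COc1cc([C@H]2OC[C@@H]3[C@@H](c4ccc(OC)c(OC)c4)OC[C@]23OC(C)=O)ccc1O | target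

**Step count and risks**

Total step count: 12. Longest linear sequence: 11 steps (1 → 2 → 6 → 7 → 9 → 12 → 13 → 14 → 15 → 16 → 17 → 18; the branch 3 → 5 → 6 is equally long).

The three steps most likely to fail:

Step 6 (intramolecular ketene cycloaddition). What may go wrong is poor facial selectivity with respect to the C6 stereocenter in the open-chain transition state, protodesilylation of the enol ether, or oligomerisation of the ketene before ring closure. The fallback sets out from 2 and 4 and comes back at 12. It makes the veratryl-bearing ring first and lets a cyclic enol ether direct an intermolecular cycloaddition. Rh2(OAc)4-catalysed O–H insertion of ethyl diazoacetate into 2 would give ethyl (3S)-3-(3,4-dimethoxyphenyl)-3-(2-ethoxy-2-oxoethoxy)propanoate F1. Dieckmann condensation (LiN(SiMe3)2, THF, −78 → 0 °C, kept cold to avoid retro-oxa-Michael loss of the C6 stereocenter) would give ethyl (2S)-2-(3,4-dimethoxyphenyl)-4-oxooxolane-3-carboxylate F2; the regioisomeric β-keto ester, if formed, leads to the same ketone. Krapcho dealkoxycarbonylation (LiCl, wet DMSO, 130 °C) would give (5S)-5-(3,4-dimethoxyphenyl)oxolan-3-one F3. Kinetic enolisation away from the ring oxygen (LiN(i-Pr)2, THF, −78 °C, then TBSCl) would give tert-butyl{[(5S)-5-(3,4-dimethoxyphenyl)-2,5-dihydrofuran-3-yl]oxy}dimethylsilane F4. Slow addition of acid chloride 4 to F4 and Et3N in toluene should generate the arylketene, which is expected to add to the enol ether with the regiochemistry of step 6 and on the face anti to the neighbouring aryl group. The kinetic adduct is expected to carry the ketene aryl group on the concave face, (1S,4S,5R,7S)-7-[4-(benzyloxy)-3-methoxyphenyl]-1-[(tert-butyldimethylsilyl)oxy]-4-(3,4-dimethoxyphenyl)-3-oxabicyclo[3.2.0]heptan-6-one F5. Equilibration of its α-aryl center with DBU should move the aryl group to the convex face and give 12.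

Step 7 (Baeyer–Villiger ring expansion). What may go wrong is competing migration of the ring-fusion carbon C5, which would give the regioisomeric lactone, or peracid oxidation of the electron-rich arenes. The fallback sets out from 12 and comes back at 15. It replaces the peracid by the photochemical ring expansion of cyclobutanones. Irradiation of 12 in methanol (Pyrex filter, λ ≥ 300 nm, NaHCO3, 0 °C) should cleave the C2–C4 bond on the benzylic side (Norrish α-cleavage), reclose the acyl–benzyl biradical on oxygen to the oxacarbene, and trap it with methanol as (1S,2R,5R,6S)-2-[4-(benzyloxy)-3-methoxyphenyl]-1-[(tert-butyldimethylsilyl)oxy]-6-(3,4-dimethoxyphenyl)-4-methoxy-3,7-dioxabicyclo[3.3.0]octane F6. Here the site of oxygen insertion is set by radical stability and not by migratory aptitude. Reduction of F6 with Et3SiH and BF3·OEt2 (CH2Cl2, −78 °C) would give 15 directly, so that 13 and 14 are bypassed.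

Step 3 (O–H insertion). What may go wrong is diversion of the rhodium carbenoid into intramolecular aromatic substitution of its own electron-rich aryl ring or into carbene dimerisation, faster than its capture by the hindered secondary alcohol. The fallback sets out from 5 and 2 and comes back at 6. It replaces carbenoid insertion by a base-free SN2 etherification. Treatment of 5 with HBr (48% aq., Et2O, 0 °C) would give 1-[4-(benzyloxy)-3-methoxyphenyl]-3-bromopropan-2-one F7. Alkylation of 2 with F7 under silver promotion (AgOTf, 2,6-di-tert-butylpyridine, CH2Cl2, 0 °C → rt) should give 6 without exposing the β-hydroxy ester to base.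

**Further compounds**

F1 | step 6 | ethyl (3S)-3-(3,4-dimethoxyphenyl)-3-(2-ethoxy-2-oxoethoxy)propanoate | CCOC(=O)C[C@H](OCC(=O)OCC)c1ccc(OC)c(OC)c1
F2 | step 6 | ethyl (2S)-2-(3,4-dimethoxyphenyl)-4-oxooxolane-3-carboxylate | CCOC(=O)C1C(=O)CO[C@@H]1c1ccc(OC)c(OC)c1
F3 | step 6 | (5S)-5-(3,4-dimethoxyphenyl)oxolan-3-one | O=C1CO[C@H](c2ccc(OC)c(OC)c2)C1
F4 | step 6 | tert-butyl{[(5S)-5-(3,4-dimethoxyphenyl)-2,5-dihydrofuran-3-yl]oxy}dimethylsilane | CC(C)(C)[Si](C)(C)OC1=C[C@@H](c2ccc(OC)c(OC)c2)OC1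
F5 | step 6 | (1S,4S,5R,7S)-7-[4-(benzyloxy)-3-methoxyphenyl]-1-[(tert-butyldimethylsilyl)oxy]-4-(3,4-dimethoxyphenyl)-3-oxabicyclo[3.2.0]heptan-6-one | COc1cc([C@@H]2C(=O)[C@@H]3[C@@H](c4ccc(OC)c(OC)c4)OC[C@]23O[Si](C)(C)C(C)(C)C)ccc1OCc1ccccc1
F6 | step 7 | (1S,2R,5R,6S)-2-[4-(benzyloxy)-3-methoxyphenyl]-1-[(tert-butyldimethylsilyl)oxy]-6-(3,4-dimethoxyphenyl)-4-methoxy-3,7-dioxabicyclo[3.3.0]octane (both C4 epimers) | COc1cc([C@H]2OC(OC)[C@@H]3[C@@H](c4ccc(OC)c(OC)c4)OC[C@]23O[Si](C)(C)C(C)(C)C)ccc1OCc1ccccc1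
F7 | step 3 | 1-[4-(benzyloxy)-3-methoxyphenyl]-3-bromopropan-2-one | COc1cc(CC(=O)CBr)ccc1OCc1ccccc1
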